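This stirred, isothermal vessel turns starting material into the intermediate, which then leaves by three exits.

| flask | starting material | second nucleophile | gas | time | remark |
|---|---|---|---|---|---|
| Thursday's | 0.10 M | 1.05 equiv (fed, over 2.0 h) | 5.3 mM (held) | 10 h | all else is in the flask from the start; the feed brings no volume worth counting |
| Monday's | 0.10 M | 1.05 equiv | 5.3 mM (held) | 10 h | everything together at the start |
| Tuesday's | 0.10 M (fed, over 30 min) | 1.05 equiv | 5.3 mM (held) | 10 h | all else is in the flask from the start; the feed brings no volume worth counting |
| Wednesday's | 0.10 M (fed, over 2.0 h) | 1.05 equiv | 5.3 mM (held) | 10 h | all else is in the flask from the start; the feed brings no volume worth counting |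

    target ⇌ isomer of the product (K1 = 1.9, k1 = 0.021 min⁻¹)
    gas ⇌ first nucleophile, rate k2*(csat - [first nucleophile]) (k2 = 23 min⁻¹, csat = 5.3 mM)
    second nucleophile + intermediate → other capture product (k3 = 430 M⁻¹ min⁻¹)
    intermediate → solvolysis product (k4 = 12 min⁻¹)
    first nucleophile + intermediate → target (k5 = 3500 M⁻¹ min⁻¹)
    starting material → intermediate (k6 = 0.59 min⁻¹)

- at the start none of first nucleophile is dissolved
- run time (Thursday's): 10 h

- the flask that comes out highest in share of target in target plus other capture product, or "all alike" when all lie within 1.5 percentage points (Thursday's / Monday's / Tuesday's / Wednesday's / all alike)
- share of target in target plus other capture product at the end, Thursday's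
- share of target in target plus other capture product at the end, Monday's
- share of target in target plus other capture product at the end, Tuesday's
- share of target in target plus other capture product at the end, Wednesday's

Keep the books on starting material, the limiting reagent. Count lifetimes first: it lasts 1.69 min, far shorter than the slow addition of 2.0 h. Take c(first nucleophile) at 5.3 mM, which gives that capture a pseudo-first-order constant of 18.6 min⁻¹ beside the solvolysis constant 12 min⁻¹. Call the half-share level the c(second nucleophile) at which that nucleophile takes half of the intermediate: 0.0710 M. Other capture then receives c/(c+level). Of the remainder, 60.7% enters the target family and the rest is solvolysis product. The relaxation half-life 0.360 h is shorter than the 10 h run, so book target at 34.5% of its family, which makes 20.9% of the remainder.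

Enter Monday's flask. It starts at 0.105 M; if about 0.5 of the starting material goes to other capture, the mean over conversion is 0.0800 M. Other capture takes 53.0% and target 9.85%, isomer of the product 18.7% and solvolysis product 18.5%, and the books close. The share is 15.7%. Tuesday's and Wednesday's flasks hold the same second-nucleophile charge, and the level contains no starting material, so book 15.7% and 15.7%. For Thursday's flask, one lifetime of feed brings 0.001483 M, far below the level. Other capture takes 2.04% and target 20.5%, so the share is 90.9%. My pick is Thursday's.

The forecast also picks Thursday's, with 89.3% for Thursday's, 15.6% for Monday's, 16.3% for Tuesday's and 16.4% for Wednesday's, holding that “feeding the starting material merely relieves slight gas-transfer depletion and changes little”. It differs from my reckoning by setting Tuesday's and Wednesday's above Monday's.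

The simulation gives Thursday's as highest: 92.5% for Thursday's, 15.4% for Monday's, 16.2% for Tuesday's and 16.3% for Wednesday's.

Hold the level against the ends: other capture stands at 52.7% on Monday's flask against my 53.0%, and at 1.56% on Thursday's against my 2.04%. At 0.0671 M of starting material the answer for Monday's flask has moved by 5 points, outside the forecast's range of 14.8% to 16.5%. Take the neighbour of Monday's flask at 0.040 M, equivalents held. If about a third of its starting material goes to other capture, its mean is 0.0353 M, below the level, so I book other capture at 33.2% and the share at 29.6%. That neighbour ends with other capture at 33.6% and a share of 28.8%.

The rate constants are invented, and the outcome is calculated.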